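**Retrosynthetic overview**

1. The flavone pyranone ring is closed last (O1–C2 and C4–C4a, with CO as C4) by Pd/CO annulation of o-iodophenol 19 with alkyne 21. Phenol 18 is symmetric about its CH2–C(OH) axis, so either ortho carbon gives the 6-substituted 5,7-dioxygenated flavone.
2. Feature: the carbocycle is isophorone with ArCH2 on its γ-carbon. In isophorone numbering the methyl carbinol carbon is C3 (β), the ArCH2-bearing methine is C4 (γ) and CMe2 is C5. The trans C3–OH/C4–CH2Ar pair therefore comes from epoxidation of C2=C3 anti to the C4 arm, Wharton transposition (C1 oxygen removed) and alkene reduction.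
3. Key disconnection: the C2–O and C3–O bonds of epoxy ketone 14 from racemic enone 13, by amine-catalysed asymmetric Weitz–Scheffer epoxidation run as a dynamic kinetic resolution of C4 through the C1=C2/C3=C4 dienamine.
4. Enone 13 by a Stork–Danheiser sequence: the Ar–CH2 bond from the cuprate of ortho-lithiated arene 2 and the 6-methylene vinylogous ester 7 (from dimedone ethyl enol ether 3), then MeLi/H3O+.
5. Ring order: the six-membered carbocycle is bought (3), then the oxirane (step 6, opened in step 7), then the pyranone (step 12).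

Key step: step 6

Remark on numbering: the terpenoid ring is numbered as isophorone throughout the discussion (C1 carbonyl carbon, C3 methyl-bearing carbon, C4 methine carrying CH2Ar, C5 CMe2). Compound names use their own systematic locants.

Assumption: the quinidine-derived 9-amino(9-deoxy)epi amine is written for step 6. If a trial on isophorone shows that it delivers oxygen to the opposite enone face, its quinine-derived pseudoenantiomer is meant.

**Route**

Step 1
Reactants: 1 3,5-bis(benzyloxy)phenol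
Product: 2 1,3-bis(benzyloxy)-5-(triisopropylsilyloxy)benzene
Conditions: TIPSCl (1.2 equiv), imidazole (2.5 equiv), DMF, rt
Reagents that add atoms: triisopropylsilyl chloride, CC(C)[Si](Cl)(C(C)C)C(C)C
Why: Imidazole-promoted silylation of the only free phenol; the bulky, non-coordinating OTIPS group later blocks its two ortho positions against lithiation.

Step 2
Reactants: 3 3-ethoxy-5,5-dimethylcyclohex-2-en-1-one
Product: 5 6-[(dimethylamino)methyl]-3-ethoxy-5,5-dimethylcyclohex-2-en-1-one (racemic), via lithium cross-conjugated enolate 4 (not isolated)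
Conditions: LDA (1.1 equiv), THF, −78 °C; then Me2N+=CH2 I− (1.3 equiv), −78 °C → rt
Reagents that add atoms: N,N-dimethylmethyleneiminium iodide (Eschenmoser's salt), C=[N+](C)C.[I-]
Why: Kinetic deprotonation of the vinylogous ester occurs at the α′ carbon (Stork–Danheiser enolate) and the iminium salt traps it in a Mannich reaction; the new stereocentre is racemic and is removed in step 3.

Step 3
Reactants: 5 6-[(dimethylamino)methyl]-3-ethoxy-5,5-dimethylcyclohex-2-en-1-one
Product: 7 3-ethoxy-5,5-dimethyl-6-methylidenecyclohex-2-en-1-one, via trimethylammonium iodide 6 (not isolated)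
Conditions: MeI (5 equiv), THF, rt; then sat. aq. NaHCO3, CH2Cl2, rt; used at once
Reagents that add atoms: none
Why: Exhaustive N-methylation makes the amine a leaving group and the β-ammonium ketone undergoes E1cB (Hofmann-type) elimination to the exocyclic enone under mild bicarbonate.

Step 4
Reactants: 2 1,3-bis(benzyloxy)-5-(triisopropylsilyloxy)benzene; 7 3-ethoxy-5,5-dimethyl-6-methylidenecyclohex-2-en-1-one
Product: 11 6-{[2,6-bis(benzyloxy)-4-(triisopropylsilyloxy)phenyl]methyl}-3-ethoxy-5,5-dimethylcyclohex-2-en-1-one (racemic), via aryllithium 8 (not isolated), via lithium diarylcuprate 9 (not isolated), via lithium enolate 10 (not isolated)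
Conditions: 2 (2.1 equiv), n-BuLi (2.05 equiv), THF, 0 °C → rt; CuI (1.0 equiv), −40 °C; 7 (1.0 equiv), −78 → −20 °C; aq. NH4Cl (excess 2 recovered)
Reagents that add atoms: none
Why: Directed ortho-metalation should occur at the carbon flanked by the two benzyloxy groups (the OTIPS flanks are blocked), and the derived Gilman diarylcuprate adds 1,4 to the unhindered exocyclic methylene in preference to the vinylogous ester; protonation of the enolate leaves the new stereocentre racemic.

Step 5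
Reactants: 11 6-{[2,6-bis(benzyloxy)-4-(triisopropylsilyloxy)phenyl]methyl}-3-ethoxy-5,5-dimethylcyclohex-2-en-1-one
Product: 13 4-{[2,6-bis(benzyloxy)-4-(triisopropylsilyloxy)phenyl]methyl}-3,5,5-trimethylcyclohex-2-en-1-one (racemic), via tertiary allylic alcohol 12 (not isolated)
Conditions: MeLi (3 equiv), anhydrous CeCl3 (3 equiv), THF, −78 °C; then 1 M HCl, THF, 0 °C → rt
Reagents that add atoms: methyllithium, [Li]C; water, O
Why: Stork–Danheiser transposition: the organocerium reagent adds 1,2 to the hindered carbonyl without enolisation, and aqueous acid ionises the tertiary allylic alcohol and hydrolyses the enol ether to the transposed enone; C4 stays racemic and the aryl silyl ether should survive dilute acid.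

Step 6
Reactants: 13 4-{[2,6-bis(benzyloxy)-4-(triisopropylsilyloxy)phenyl]methyl}-3,5,5-trimethylcyclohex-2-en-1-one (racemic)
Product: 14 (1R,5S,6R)-5-{[2,6-bis(benzyloxy)-4-(triisopropylsilyloxy)phenyl]methyl}-4,4,6-trimethyl-7-oxabicyclo[4.1.0]heptan-2-one (oxirane trans to the arylmethyl arm)
Conditions: 9-amino(9-deoxy)epi-quinidine (20 mol %), CF3CO2H (40 mol %), 1,4-dioxane, 50 °C, 2 h pre-equilibration; then 50 % aq. H2O2 (1.5 equiv) by syringe pump over 24 h, 50 °C
Reagents that add atoms: hydrogen peroxide, OO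
Why: Proposed new method: the primary amine condenses with the C1 carbonyl to an iminium ion, hydrogen peroxide adds to C3, and the β-peroxy enamine closes the oxirane by 3-exo-tet attack of C2 on the peroxide oxygen bound to C3 with loss of water, hydrolysis then releasing the catalyst. The closest known reaction type is the primary-amine-salt (iminium) catalysed asymmetric Weitz–Scheffer epoxidation of 3-substituted cyclohex-2-enones with aqueous H2O2; new here is its use as a dynamic kinetic resolution of a γ-stereocentre. C3 and C2 (one event, since the oxirane must be cis-fused) are set by the catalyst, whose protonated quinuclidine steers the peroxide to one face of the iminium, combined with approach anti to the C4 arm, which A(1,2) strain with the C3 methyl holds pseudoaxial over the other face; only (4S)-13 offers both at once. C4 is set by equilibration: loss of H4 from the iminium gives the ring dienamine (C1=C2, C3=C4), the γ-deprotonation that also interconverts α- and β-isophorone, and reprotonation returns either enantiomer, so (4R)-13 should drain through the matched (4S) iminium. The step needs racemisation to outrun epoxidation of the mismatched iminium, which the acid co-catalyst, 50 °C and slow dosing of the oxidant are meant to secure. In 14 the former C4 is no longer vinylogously acidic, so its configuration is locked once the oxirane has formed.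

Step 7
Reactants: 14 (1R,5S,6R)-5-{[2,6-bis(benzyloxy)-4-(triisopropylsilyloxy)phenyl]methyl}-4,4,6-trimethyl-7-oxabicyclo[4.1.0]heptan-2-one
Product: 16 (1S,6S)-6-{[2,6-bis(benzyloxy)-4-(triisopropylsilyloxy)phenyl]methyl}-1,5,5-trimethylcyclohex-2-en-1-ol, via epoxy hydrazone 15 (not isolated)
Conditions: N2H4·H2O (3 equiv), AcOH (0.3 equiv), MeOH, 0 °C → rt
Reagents that add atoms: none
Why: Wharton transposition: the hydrazone opens the oxirane to an allylic diazene that loses N2, placing the alkene at C1=C2 and leaving the C3–O bond, and hence the C3 and C4 configurations, untouched.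

Step 8
Reactants: 16 (1S,6S)-6-{[2,6-bis(benzyloxy)-4-(triisopropylsilyloxy)phenyl]methyl}-1,5,5-trimethylcyclohex-2-en-1-ol
Product: 17 (1S,2S)-2-{[2,6-bis(benzyloxy)-4-(triisopropylsilyloxy)phenyl]methyl}-1,3,3-trimethylcyclohexan-1-ol
Conditions: 2-nitrobenzenesulfonylhydrazide (5 equiv, in portions), Et3N, CH2Cl2, rt
Reagents that add atoms: none
Why: Diimide reduction: concerted syn transfer of H2 to the cis-disubstituted ring alkene, leaving benzyl ethers, silyl ether and tertiary alcohol alone; no stereocentre is made or touched.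

Step 9
Reactants: 17 (1S,2S)-2-{[2,6-bis(benzyloxy)-4-(triisopropylsilyloxy)phenyl]methyl}-1,3,3-trimethylcyclohexan-1-ol
Product: 18 3,5-bis(benzyloxy)-4-{[(1S,2S)-2-hydroxy-2,6,6-trimethylcyclohexyl]methyl}phenol
Conditions: TBAF (1.2 equiv), AcOH (1.2 equiv), THF, 0 °C → rt
Reagents that add atoms: none
Why: Fluoride-induced cleavage of the aryl silyl ether; the acetic acid buffer keeps the electron-rich phenoxide from air oxidation.

Step 10
Reactants: 18 3,5-bis(benzyloxy)-4-{[(1S,2S)-2-hydroxy-2,6,6-trimethylcyclohexyl]methyl}phenol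
Product: 19 3,5-bis(benzyloxy)-2-iodo-4-{[(1S,2S)-2-hydroxy-2,6,6-trimethylcyclohexyl]methyl}phenol
Conditions: N-iodosuccinimide (1.0 equiv), CH2Cl2, −20 → 0 °C, dark
Reagents that add atoms: N-iodosuccinimide, O=C1CCC(=O)N1I
Why: Electrophilic aromatic iodination ortho to the free hydroxyl; the para position is occupied and the two ortho sites are equivalent by symmetry, so one equivalent at low temperature should give a single mono-iodide.

Step 11
Reactants: 20 3,4-bis(benzyloxy)benzaldehyde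
Product: 21 1,2-bis(benzyloxy)-4-ethynylbenzene
Conditions: dimethyl (1-diazo-2-oxopropyl)phosphonate (1.3 equiv), K2CO3 (2 equiv), MeOH, rt
Reagents that add atoms: dimethyl (1-diazo-2-oxopropyl)phosphonate (Ohira–Bestmann reagent), COP(=O)(OC)C(=[N+]=[N-])C(C)=O
Why: Seyferth–Gilbert homologation in the Ohira–Bestmann variant converts the aryl aldehyde into the terminal alkyne under mild base that benzyl ethers tolerate.

Step 12
Reactants: 19 3,5-bis(benzyloxy)-2-iodo-4-{[(1S,2S)-2-hydroxy-2,6,6-trimethylcyclohexyl]methyl}phenol; 21 1,2-bis(benzyloxy)-4-ethynylbenzene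
Product: 24 5,7-bis(benzyloxy)-2-[3,4-bis(benzyloxy)phenyl]-6-{[(1S,2S)-2-hydroxy-2,6,6-trimethylcyclohexyl]methyl}-4H-chromen-4-one, via hydroxyaryl ynone 22 (not isolated), via diethylamino enaminone 23 (not isolated)
Conditions: 21 (1.5 equiv), PdCl2(dppf) (5 mol %), CO (20 bar), Et2NH, 120 °C
Reagents that add atoms: carbon monoxide, [C-]#[O+]
Why: Pd-catalysed carbonylative Sonogashira coupling gives the o-hydroxyaryl ynone, diethylamine adds to it, and the phenol closes the pyranone by addition–elimination on the enaminone (overall 6-endo), which favours the flavone over the aurone.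

Step 13
Reactants: 24 5,7-bis(benzyloxy)-2-[3,4-bis(benzyloxy)phenyl]-6-{[(1S,2S)-2-hydroxy-2,6,6-trimethylcyclohexyl]methyl}-4H-chromen-4-one
Product: 25 2-(3,4-dihydroxyphenyl)-5,7-dihydroxy-6-{[(1S,2S)-2-hydroxy-2,6,6-trimethylcyclohexyl]methyl}-4H-chromen-4-one (CNP0257603.1)
Conditions: H2 (1 atm), 10 % Pd/C, EtOAc–MeOH, rt, stopped at four equivalents of uptake
Reagents that add atoms: none
Why: Catalytic hydrogenolysis of the four benzyl ethers under neutral conditions; the conjugated flavone C2=C3 bond and the non-benzylic tertiary alcohol should survive, and no acid is present that could ionise the carbinol.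

**Compound list**

1 | 3,5-bis(benzyloxy)phenol | Oc1cc(OCc2ccccc2)cc(OCc2ccccc2)c1 | starting material
2 | 1,3-bis(benzyloxy)-5-(triisopropylsilyloxy)benzene | CC(C)[Si](Oc1cc(OCc2ccccc2)cc(OCc2ccccc2)c1)(C(C)C)C(C)C | intermediate
3 | 3-ethoxy-5,5-dimethylcyclohex-2-en-1-one | CCOC1=CC(=O)CC(C)(C)C1 | starting material
4 | lithium 5-ethoxy-3,3-dimethylcyclohexa-1,5-dien-1-olate | CCOC1=CC(O[Li])=CC(C)(C)C1 | intermediate
5 | 6-[(dimethylamino)methyl]-3-ethoxy-5,5-dimethylcyclohex-2-en-1-one (racemic) | CCOC1=CC(=O)C(CN(C)C)C(C)(C)C1 | intermediate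
6 | [(4-ethoxy-6,6-dimethyl-2-oxocyclohex-3-en-1-yl)methyl]trimethylammonium iodide | CCOC1=CC(=O)C(C[N+](C)(C)C)C(C)(C)C1.[I-] | intermediate
7 | 3-ethoxy-5,5-dimethyl-6-methylidenecyclohex-2-en-1-one | CCOC1=CC(=O)C(=C)C(C)(C)C1 | intermediate
8 | [2,6-bis(benzyloxy)-4-(triisopropylsilyloxy)phenyl]lithium | [Li]c1c(OCc2ccccc2)cc(O[Si](C(C)C)(C(C)C)C(C)C)cc1OCc1ccccc1 | intermediate
9 | lithium bis[2,6-bis(benzyloxy)-4-(triisopropylsilyloxy)phenyl]cuprate | [Li+].[Cu-](c1c(OCc2ccccc2)cc(O[Si](C(C)C)(C(C)C)C(C)C)cc1OCc1ccccc1)c1c(OCc2ccccc2)cc(O[Si](C(C)C)(C(C)C)C(C)C)cc1OCc1ccccc1 | intermediate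
10 | lithium 2-{[2,6-bis(benzyloxy)-4-(triisopropylsilyloxy)phenyl]methyl}-5-ethoxy-3,3-dimethylcyclohexa-1,5-dien-1-olate | CCOC1=CC(O[Li])=C(Cc2c(OCc3ccccc3)cc(O[Si](C(C)C)(C(C)C)C(C)C)cc2OCc2ccccc2)C(C)(C)C1 | intermediate
11 | 6-{[2,6-bis(benzyloxy)-4-(triisopropylsilyloxy)phenyl]methyl}-3-ethoxy-5,5-dimethylcyclohex-2-en-1-one (racemic) | CCOC1=CC(=O)C(Cc2c(OCc3ccccc3)cc(O[Si](C(C)C)(C(C)C)C(C)C)cc2OCc2ccccc2)C(C)(C)C1 | intermediate
12 | 6-{[2,6-bis(benzyloxy)-4-(triisopropylsilyloxy)phenyl]methyl}-3-ethoxy-1,5,5-trimethylcyclohex-2-en-1-ol (diastereomer mixture) | CCOC1=CC(C)(O)C(Cc2c(OCc3ccccc3)cc(O[Si](C(C)C)(C(C)C)C(C)C)cc2OCc2ccccc2)C(C)(C)C1 | intermediate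
13 | 4-{[2,6-bis(benzyloxy)-4-(triisopropylsilyloxy)phenyl]methyl}-3,5,5-trimethylcyclohex-2-en-1-one (racemic) | CC1=CC(=O)CC(C)(C)C1Cc1c(OCc2ccccc2)cc(O[Si](C(C)C)(C(C)C)C(C)C)cc1OCc1ccccc1 | intermediate
14 | (1R,5S,6R)-5-{[2,6-bis(benzyloxy)-4-(triisopropylsilyloxy)phenyl]methyl}-4,4,6-trimethyl-7-oxabicyclo[4.1.0]heptan-2-one | CC1(C)CC(=O)[C@@H]2O[C@]2(C)[C@H]1Cc1c(OCc2ccccc2)cc(O[Si](C(C)C)(C(C)C)C(C)C)cc1OCc1ccccc1 | intermediate
15 | hydrazone of 14 (C=N geometry not defined) | CC1(C)CC(=NN)[C@@H]2O[C@]2(C)[C@H]1Cc1c(OCc2ccccc2)cc(O[Si](C(C)C)(C(C)C)C(C)C)cc1OCc1ccccc1 | intermediate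
16 | (1S,6S)-6-{[2,6-bis(benzyloxy)-4-(triisopropylsilyloxy)phenyl]methyl}-1,5,5-trimethylcyclohex-2-en-1-ol | CC1(C)CC=C[C@](C)(O)[C@H]1Cc1c(OCc2ccccc2)cc(O[Si](C(C)C)(C(C)C)C(C)C)cc1OCc1ccccc1 | intermediate
17 | (1S,2S)-2-{[2,6-bis(benzyloxy)-4-(triisopropylsilyloxy)phenyl]methyl}-1,3,3-trimethylcyclohexan-1-ol | CC1(C)CCC[C@](C)(O)[C@H]1Cc1c(OCc2ccccc2)cc(O[Si](C(C)C)(C(C)C)C(C)C)cc1OCc1ccccc1 | intermediate
18 | 3,5-bis(benzyloxy)-4-{[(1S,2S)-2-hydroxy-2,6,6-trimethylcyclohexyl]methyl}phenol | CC1(C)CCC[C@](C)(O)[C@H]1Cc1c(OCc2ccccc2)cc(O)cc1OCc1ccccc1 | intermediate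
19 | 3,5-bis(benzyloxy)-2-iodo-4-{[(1S,2S)-2-hydroxy-2,6,6-trimethylcyclohexyl]methyl}phenol | CC1(C)CCC[C@](C)(O)[C@H]1Cc1c(OCc2ccccc2)cc(O)c(I)c1OCc1ccccc1 | intermediate
20 | 3,4-bis(benzyloxy)benzaldehyde | O=Cc1ccc(OCc2ccccc2)c(OCc2ccccc2)c1 | starting material
21 | 1,2-bis(benzyloxy)-4-ethynylbenzene | C#Cc1ccc(OCc2ccccc2)c(OCc2ccccc2)c1 | intermediate
22 | 1-(2,4-bis(benzyloxy)-6-hydroxy-3-{[(1S,2S)-2-hydroxy-2,6,6-trimethylcyclohexyl]methyl}phenyl)-3-[3,4-bis(benzyloxy)phenyl]prop-2-yn-1-one | CC1(C)CCC[C@](C)(O)[C@H]1Cc1c(OCc2ccccc2)cc(O)c(C(=O)C#Cc2ccc(OCc3ccccc3)c(OCc3ccccc3)c2)c1OCc1ccccc1 | intermediate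
23 | 1-(2,4-bis(benzyloxy)-6-hydroxy-3-{[(1S,2S)-2-hydroxy-2,6,6-trimethylcyclohexyl]methyl}phenyl)-3-[3,4-bis(benzyloxy)phenyl]-3-(diethylamino)prop-2-en-1-one (C=C geometry not defined) | CC1(C)CCC[C@](C)(O)[C@H]1Cc1c(OCc2ccccc2)cc(O)c(C(=O)C=C(N(CC)CC)c2ccc(OCc3ccccc3)c(OCc3ccccc3)c2)c1OCc1ccccc1 | intermediate
24 | 5,7-bis(benzyloxy)-2-[3,4-bis(benzyloxy)phenyl]-6-{[(1S,2S)-2-hydroxy-2,6,6-trimethylcyclohexyl]methyl}-4H-chromen-4-one | CC1(C)CCC[C@](C)(O)[C@H]1Cc1c(OCc2ccccc2)cc2oc(-c3ccc(OCc4ccccc4)c(OCc4ccccc4)c3)cc(=O)c2c1OCc1ccccc1 | intermediate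
25 | 2-(3,4-dihydroxyphenyl)-5,7-dihydroxy-6-{[(1S,2S)-2-hydroxy-2,6,6-trimethylcyclohexyl]methyl}-4H-chromen-4-one | CC1(C)CCC[C@](C)(O)[C@H]1Cc1c(O)cc2oc(-c3ccc(O)c(O)c3)cc(=O)c2c1O | target

**Totals**

Total step count: 13. Longest linear sequence: 11 steps (3 → 5 → 7 → 11 → 13 → 14 → 16 → 17 → 18 → 19 → 24 → 25; steps 2–10, 12, 13).

**Steps most likely to fail**

Step 6. γ-Deprotonation at the congested C4 methine may be slower than epoxidation of the mismatched iminium. The step would then stop as a kinetic resolution or lose diastereoselectivity, and iminium formation or β-attack at the fully substituted C3 may also be sluggish.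

Fallback, from 13 back to 14, by known reactions:
- rac-13 would be reduced with BH3·SMe2 and the Corey–Bakshi–Shibata oxazaborolidine ((R)-Me-CBS by the usual model), so that C1 becomes S in both C4 epimers.
- Chromatography should separate the trans alcohol (1S,4S)-4-{[2,6-bis(benzyloxy)-4-(triisopropylsilyloxy)phenyl]methyl}-3,5,5-trimethylcyclohex-2-en-1-ol F1 from its cis (1S,4R) epimer F2.
- Hydroxyl-directed epoxidation of F1 with VO(acac)2/t-BuOOH should put the oxirane syn to OH and therefore anti to the arm, giving the epoxy alcohol (1S,2S,5S,6R)-5-{[2,6-bis(benzyloxy)-4-(triisopropylsilyloxy)phenyl]methyl}-4,4,6-trimethyl-7-oxabicyclo[4.1.0]heptan-2-ol F3.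
- Dess–Martin oxidation of F3 gives 14.

Step 12. CO insertion at the crowded, electron-rich aryl–palladium may be slow. Direct alkynylation with benzofuran formation, aminocarbonylation by diethylamine, or 5-exo closure to the aurone would then compete.

Fallback, from 18 back to 24 through 22:
- Magnesium-mediated ortho-formylation of 18 (MgCl2, Et3N, paraformaldehyde, MeCN, reflux) would give 2,4-bis(benzyloxy)-6-hydroxy-3-{[(1S,2S)-2-hydroxy-2,6,6-trimethylcyclohexyl]methyl}benzaldehyde F4.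
- The lithium acetylide of 21 (n-BuLi, THF, −78 °C, 3.5 equiv to cover the phenoxide and the alkoxide) would add to give the propargylic alcohol 1-(2,4-bis(benzyloxy)-6-hydroxy-3-{[(1S,2S)-2-hydroxy-2,6,6-trimethylcyclohexyl]methyl}phenyl)-3-[3,4-bis(benzyloxy)phenyl]prop-2-yn-1-ol F5.
- MnO2 would oxidise F5 to ynone 22, which is isolated this time and closed with Et2NH in EtOH through 23 to flavone 24.

Step 4. Deprotonation at a benzylic OCH2 (Wittig rearrangement) may compete with ring lithiation, or transfer of the di-ortho-substituted aryl group may be slow while enone 7 oligomerises.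

Fallback, from 1 back to 11:
- Vilsmeier–Haack formylation of 1 (POCl3, DMF) para to the hydroxyl would give 2,6-bis(benzyloxy)-4-hydroxybenzaldehyde F6 after removal of the ortho isomer.
- TIPSCl/imidazole gives 2,6-bis(benzyloxy)-4-(triisopropylsilyloxy)benzaldehyde F7.
- NaBH4 gives [2,6-bis(benzyloxy)-4-(triisopropylsilyloxy)phenyl]methanol F8.
- MsCl, Et3N and LiCl at −20 °C give 1,3-bis(benzyloxy)-2-(chloromethyl)-5-(triisopropylsilyloxy)benzene F9, which is used cold and crude to alkylate lithium enolate 4 (THF/DMPU, −78 °C). This gives 11 directly and bypasses 5–10.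

**Further compounds**

F1 | step 6 | (1S,4S)-4-{[2,6-bis(benzyloxy)-4-(triisopropylsilyloxy)phenyl]methyl}-3,5,5-trimethylcyclohex-2-en-1-ol | CC1=C[C@@H](O)CC(C)(C)[C@@H]1Cc1c(OCc2ccccc2)cc(O[Si](C(C)C)(C(C)C)C(C)C)cc1OCc1ccccc1
F2 | step 6 | (1S,4R)-4-{[2,6-bis(benzyloxy)-4-(triisopropylsilyloxy)phenyl]methyl}-3,5,5-trimethylcyclohex-2-en-1-ol | CC1=C[C@@H](O)CC(C)(C)[C@H]1Cc1c(OCc2ccccc2)cc(O[Si](C(C)C)(C(C)C)C(C)C)cc1OCc1ccccc1
F3 | step 6 | (1S,2S,5S,6R)-5-{[2,6-bis(benzyloxy)-4-(triisopropylsilyloxy)phenyl]methyl}-4,4,6-trimethyl-7-oxabicyclo[4.1.0]heptan-2-ol | CC1(C)C[C@H](O)[C@@H]2O[C@]2(C)[C@H]1Cc1c(OCc2ccccc2)cc(O[Si](C(C)C)(C(C)C)C(C)C)cc1OCc1ccccc1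
F4 | step 12 | 2,4-bis(benzyloxy)-6-hydroxy-3-{[(1S,2S)-2-hydroxy-2,6,6-trimethylcyclohexyl]methyl}benzaldehyde | CC1(C)CCC[C@](C)(O)[C@H]1Cc1c(OCc2ccccc2)cc(O)c(C=O)c1OCc1ccccc1
F5 | step 12 | 1-(2,4-bis(benzyloxy)-6-hydroxy-3-{[(1S,2S)-2-hydroxy-2,6,6-trimethylcyclohexyl]methyl}phenyl)-3-[3,4-bis(benzyloxy)phenyl]prop-2-yn-1-ol (carbinol epimers) | CC1(C)CCC[C@](C)(O)[C@H]1Cc1c(OCc2ccccc2)cc(O)c(C(O)C#Cc2ccc(OCc3ccccc3)c(OCc3ccccc3)c2)c1OCc1ccccc1
F6 | step 4 | 2,6-bis(benzyloxy)-4-hydroxybenzaldehyde | O=Cc1c(OCc2ccccc2)cc(O)cc1OCc1ccccc1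
F7 | step 4 | 2,6-bis(benzyloxy)-4-(triisopropylsilyloxy)benzaldehyde | O=Cc1c(OCc2ccccc2)cc(O[Si](C(C)C)(C(C)C)C(C)C)cc1OCc1ccccc1
F8 | step 4 | [2,6-bis(benzyloxy)-4-(triisopropylsilyloxy)phenyl]methanol | OCc1c(OCc2ccccc2)cc(O[Si](C(C)C)(C(C)C)C(C)C)cc1OCc1ccccc1
F9 | step 4 | 1,3-bis(benzyloxy)-2-(chloromethyl)-5-(triisopropylsilyloxy)benzene | ClCc1c(OCc2ccccc2)cc(O[Si](C(C)C)(C(C)C)C(C)C)cc1OCc1ccccc1
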